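**Retrosynthetic overview**
- Target ⇐ tricyclic β,γ‑unsaturated keto ester: reduce ketone and ester, then swap the C16 silyl ether for acetate while the 18,20‑diol is masked as an acetonide.
- C10=C11(CH3)/C19H2 ⇐ macrocyclic ene‑dione, by organocerium addition at C11 and SmI2 vinylogous deoxygenation.
- 11‑Membered ring ⇐ B‑alkyl Suzuki macrocyclisation (C2–C3), which also delivers the exocyclic methylene.
- cis‑Hydrindane (C13, C14, C16, C17) ⇐ amine‑catalysed formal [3+2] (Michael/aldol) of succinaldehyde onto a quinone‑monoketal β‑keto ester made from methyl 4‑bromosalicylate (Negishi coupling, oxidative dearomatisation).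
- C6 stereocentre ⇐ cinchona‑catalysed methanolysis of 3‑methylglutaric anhydride. Ring order: six (arene‑derived) → five → eleven.

Assumption: one‑flask sequences through a non‑isolated intermediate count as one step; succinaldehyde is bought as its aqueous solution and distilled before use.
Locants (own map, target SMILES in reading order): C1 (=CH2), C2, C3, C4, C5, C6 (methyl C7), C8, C9, C10=C11 (methyl C12), C13, C14, C15, C16 (OAc), C17 (C20 = CH2OH), C18 (OH), C19. Target = (6S,13S,14R,16R,17R,18S).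

**Route**

Step 1
Reactants: 1 3-methylglutaric anhydride
Product: 2 (3R)-5-methoxy-3-methyl-5-oxopentanoic acid
Conditions: MeOH (10 equiv), (DHQD)2AQN or (DHQ)2AQN (whichever pseudoenantiomer gives the R hemiester, 5–10 mol%), Et2O, −20 °C
Reagents that add atoms: methanol, CO
Why: Cinchona‑alkaloid (general‑base) catalysed alcoholytic desymmetrisation of a meso anhydride opens one enantiotopic carbonyl and sets the C6 stereocentre in high ee.

Step 2
Reactants: 2 (3R)-5-methoxy-3-methyl-5-oxopentanoic acid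
Product: 4 (4R)-4-methyloxan-2-one, via hydroxy ester 3 (not isolated)
Conditions: BH3·SMe2, THF, 0 °C → rt; then TsOH (cat.), PhMe, 60 °C
Reagents that add atoms: none
Why: Chemoselective borane reduction of the acid beside the ester, then acid‑catalysed lactonisation; the stereocentre is not touched.

Step 3
Reactants: 4 (4R)-4-methyloxan-2-one
Product: 6 (3S)-3-methylhex-5-en-1-ol, via lactol 5 (not isolated)
Conditions: DIBAL‑H, CH2Cl2, −78 °C; then Ph3PCH3Br/KOtBu (2.5 equiv), THF, 0 °C → rt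
Reagents that add atoms: methyltriphenylphosphonium bromide (as its ylide), C[P+](c1ccccc1)(c1ccccc1)c1ccccc1.[Br-]
Why: DIBAL half‑reduction to the lactol and Wittig methylenation of its open hydroxy‑aldehyde form.

Step 4
Reactants: 6 (3S)-3-methylhex-5-en-1-ol
Product: 7 (4S)-6-iodo-4-methylhex-1-ene
Conditions: I2, PPh3, imidazole, CH2Cl2, 0 °C
Reagents that add atoms: iodine, II
Why: Appel‑type iodination (SN2 at the primary carbinol carbon).

Step 5
Reactants: 7 (4S)-6-iodo-4-methylhex-1-ene; 8 methyl 4-bromo-2-hydroxybenzoate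
Product: 11 methyl 2-hydroxy-4-[(3R)-3-methylhex-5-en-1-yl]benzoate, via alkyllithium 9 (not isolated), via alkylzinc chloride 10 (not isolated)
Conditions: t‑BuLi (2 equiv), Et2O/pentane, −78 °C; ZnCl2, THF, −78 → 0 °C; then 8 (0.8 equiv), Pd(OAc)2 (2 mol%), SPhos (4 mol%), THF, rt
Reagents that add atoms: none
Why: I/Li exchange at −78 °C (no 5‑exo cyclisation at this temperature), transmetalation to zinc and Negishi sp3–sp2 coupling, which tolerates the ester and the free phenol.

Step 6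
Reactants: 11 methyl 2-hydroxy-4-[(3R)-3-methylhex-5-en-1-yl]benzoate
Product: 13 methyl 3,3-dimethoxy-4-[(3R)-3-methylhex-5-en-1-yl]-6-oxocyclohexa-1,4-diene-1-carboxylate, via hydroquinone monomethyl ether 12 (not isolated)
Conditions: PhI(OAc)2 (2.2 equiv), MeOH, 0 °C → rt
Reagents that add atoms: methanol, CO
Why: Hypervalent‑iodine oxidative dearomatisation: para‑methoxylation of the phenol, then a second oxidation with methanol capture gives the p‑quinone monoketal; no stereocentre is involved.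

Step 7
Reactants: 13 methyl 3,3-dimethoxy-4-[(3R)-3-methylhex-5-en-1-yl]-6-oxocyclohexa-1,4-diene-1-carboxylate; 14 butanedial (succinaldehyde)
Product: 16 methyl (1R,3R,3aR,7aS)-3-formyl-1-hydroxy-4,4-dimethoxy-5-[(3R)-3-methylhex-5-en-1-yl]-7-oxo-1,2,3,3a,4,7-hexahydro-7aH-indene-7a-carboxylate (cis‑fused; CHO cis to C‑4, OH cis to CO2Me), via Michael adduct 15 (not isolated)
Conditions: 14 (3 equiv), (S)-α,α-diphenylprolinol trimethylsilyl ether (20 mol%), 4‑nitrophenol (20 mol%), MeCN, 0 °C → rt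
Reagents that add atoms: none
Why: Proposed new method: an amine‑catalysed domino Michael/aldol (formal [3+2]) between a dialdehyde and a cyclic alkylidene β‑keto ester — the (E)‑enamine of succinaldehyde, shielded on one face by the diarylmethyl silyl ether, adds through the usual synclinal (syn‑selective) transition state to the doubly activated C13=C17 bond (C10 is fully substituted, so the other enone arm is inert), setting C14 and C13 with the formyl group cis to C11; after iminium hydrolysis the β‑keto ester enol closes 5‑exo onto the second formyl group from the face of C14, which enforces the cis ring fusion and the C17 quaternary centre, and the reversible aldol should settle the 16‑OH on the convex face cis to the ester; the closest known reaction types are the diarylprolinol‑silyl‑ether formal [3+2] (Michael/Henry) of succinaldehyde with nitroalkenes and enamine Michael additions of aldehydes to alkylidene malonates, and new here are the quinone‑monoketal β‑keto ester acceptor and the aldol termination that forges an all‑carbon quaternary centre.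

Step 8
Reactants: 16 (aldol adduct, name as above)
Product: 17 methyl (1R,3R,3aR,7aS)-1-[(tert-butyldimethylsilyl)oxy]-3-formyl-4,4-dimethoxy-5-[(3R)-3-methylhex-5-en-1-yl]-7-oxo-1,2,3,3a,4,7-hexahydro-7aH-indene-7a-carboxylate
Conditions: TBSOTf, 2,6‑lutidine, CH2Cl2, −78 °C
Reagents that add atoms: tert‑butyldimethylsilyl triflate, CC(C)(C)[Si](C)(C)OS(=O)(=O)C(F)(F)F
Why: O‑Silylation blocks retro‑aldol/aromatisation and differentiates O16 from the oxygens made later.

Step 9
Reactants: 17 (TBS ether aldehyde, name as above)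
Product: 19 methyl (1R,3R,3aR,7aS)-3-acetyl-1-[(tert-butyldimethylsilyl)oxy]-4,4-dimethoxy-5-[(3R)-3-methylhex-5-en-1-yl]-7-oxo-1,2,3,3a,4,7-hexahydro-7aH-indene-7a-carboxylate, via silyl ketone 18 (not isolated)
Conditions: TMSCHN2 (1.5 equiv), MgBr2·OEt2 (20 mol%), CH2Cl2, −20 → 0 °C; then MeOH, rt
Reagents that add atoms: trimethylsilyldiazomethane, C[Si](C)(C)C=[N+]=[N-]
Why: Diazoalkane homologation of the aldehyde to the methyl ketone (1,2‑hydride shift with loss of N2, then protodesilylation) under near‑neutral conditions that leave C14 intact.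

Step 10
Reactants: 19 (methyl ketone, name as above)
Product: 21 methyl (1R,3R,3aR,7aS)-1-[(tert-butyldimethylsilyl)oxy]-4,4-dimethoxy-5-[(3R)-3-methylhex-5-en-1-yl]-7-oxo-3-{1-[(trifluoromethanesulfonyl)oxy]ethenyl}-1,2,3,3a,4,7-hexahydro-7aH-indene-7a-carboxylate, via potassium enolate 20 (not isolated)
Conditions: KHMDS (1.05 equiv), THF, −78 °C; PhNTf2, −78 → −40 °C
Reagents that add atoms: N‑phenylbis(trifluoromethanesulfonimide), O=S(=O)(N(c1ccccc1)S(=O)(=O)C(F)(F)F)C(F)(F)F
Why: Kinetic deprotonation at the methyl group (not the hindered C14–H) and O‑triflation give the 2‑triflyloxy‑1‑alkene, the precursor of the exocyclic methylene.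

Step 11
Reactants: 21 (vinyl triflate, name as above)
Product: 24 tricyclic ene‑dione: methyl (6S,13R,14R,16R,17S)-16-[(tert-butyldimethylsilyl)oxy]-6-methyl-2-methylidene-11,18-dioxo tricycle with C10=C19, 17‑CO2Me and the 11‑membered ring C2–C3–C4–C5–C6–C8–C9–C10–C11–C13–C14, via alkylborane 22 (not isolated), via macrocyclic ketal 23 (not isolated)
Conditions: 9‑BBN‑H (1.3 equiv), THF, 0 °C → rt; slow addition to PdCl2(dppf) (10 mol%), AsPh3 (20 mol%), aq. K3PO4, DMF/THF, 40 °C, 2 mM; then 1 M HCl, THF, rt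
Reagents that add atoms: water, O
Why: Chemoselective hydroboration of the monosubstituted alkene and intramolecular B‑alkyl Suzuki–Miyaura coupling under high dilution close the 11‑membered ring at C2–C3 on the face fixed by C14, and the acidic work‑up hydrolyses the dimethyl ketal.

Step 12
Reactants: 24 (tricyclic ene‑dione, as above)
Product: 26 methyl (6S,13S,14R,16R,17S)-16-[(tert-butyldimethylsilyl)oxy]-6,11-dimethyl-2-methylidene-18-oxo tricycle with C10=C11 and C19H2 (β,γ‑unsaturated keto ester), via tertiary carbinol 25 (not isolated)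
Conditions: MeMgBr/CeCl3, THF, −78 °C; then SmI2 (3 equiv), HMPA, t‑BuOH, −78 → −20 °C
Reagents that add atoms: methylmagnesium bromide, C[Mg]Br
Why: Organocerium 1,2‑addition to the C11 carbonyl (C18 is flanked by the quaternary C17), then SmI2 reduction of the γ‑oxygenated enone with β‑elimination (vinylogous α‑deoxygenation) gives C10=C11 and C19H2 regiospecifically; both C11 epimers of 25 converge.

Step 13
Reactants: 26 (β,γ‑unsaturated keto ester, as above)
Product: 27 (6S,13S,14R,16R,17R,18S)-16-[(tert-butyldimethylsilyl)oxy] 18,20‑diol (target skeleton with OTBS in place of OAc)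
Conditions: LiAlH4, THF, −78 → 0 °C; Rochelle salt work‑up
Reagents that add atoms: none
Why: Hydride reduction of the ester to CH2OH and of the C18 ketone by axial attack anti to the axial C17–C20 bond (Felkin–Anh), expected to give the equatorial 18‑OH cis to C20.

Step 14
Reactants: 27 (silyl ether diol, as above)
Product: 28 (6S,13S,14R,16R,17R,18S) 18,20‑O‑isopropylidene acetal of 27 (16‑OTBS)
Conditions: 2,2‑dimethoxypropane, PPTS (10 mol%), CH2Cl2, rt
Reagents that add atoms: 2,2‑dimethoxypropane, COC(C)(C)OC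
Why: Acid‑catalysed transketalisation on the only free 1,3‑diol.

Step 15
Reactants: 28 (acetonide silyl ether, as above)
Product: 31 CNP0228496.1, (6S,13S,14R,16R,17R,18S) 16‑acetate 18,20‑diol, via alcohol 29 (not isolated), via acetate 30 (not isolated)
Conditions: TBAF, THF, 45 °C; then Ac2O, DMAP, pyridine, rt; then AcOH/H2O (4:1), 40 °C
Reagents that add atoms: acetic anhydride, CC(=O)OC(C)=O
Why: Fluoride desilylation, DMAP‑catalysed acetylation of the only free hydroxyl, then mild acid hydrolysis of the acetonide, which spares the acetate and both alkenes.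

**Compound list**
1 | 3-methylglutaric anhydride | CC1CC(=O)OC(=O)C1 | starting material
2 | (3R)-5-methoxy-3-methyl-5-oxopentanoic acid | COC(=O)C[C@H](C)CC(=O)O | intermediate
3 | methyl (3R)-5-hydroxy-3-methylpentanoate | COC(=O)C[C@H](C)CCO | intermediate
4 | (4R)-4-methyloxan-2-one | O=C1C[C@H](C)CCO1 | intermediate
5 | (4R)-4-methyloxan-2-ol (lactol, anomers) | OC1C[C@H](C)CCO1 | intermediate
6 | (3S)-3-methylhex-5-en-1-ol | C=CC[C@H](C)CCO | intermediate
7 | (4S)-6-iodo-4-methylhex-1-ene | C=CC[C@H](C)CCI | intermediate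
8 | methyl 4-bromo-2-hydroxybenzoate | COC(=O)c1ccc(Br)cc1O | starting material
9 | [(3R)-3-methylhex-5-en-1-yl]lithium | C=CC[C@H](C)CC[Li] | intermediate
10 | chloro[(3S)-3-methylhex-5-en-1-yl]zinc | C=CC[C@H](C)CC[Zn]Cl | intermediate
11 | methyl 2-hydroxy-4-[(3R)-3-methylhex-5-en-1-yl]benzoate | C=CC[C@H](C)CCc1ccc(C(=O)OC)c(O)c1 | intermediate
12 | methyl 2-hydroxy-5-methoxy-4-[(3R)-3-methylhex-5-en-1-yl]benzoate | C=CC[C@H](C)CCc1cc(O)c(C(=O)OC)cc1OC | intermediate
13 | methyl 3,3-dimethoxy-4-[(3R)-3-methylhex-5-en-1-yl]-6-oxocyclohexa-1,4-diene-1-carboxylate | C=CC[C@H](C)CCC1=CC(=O)C(C(=O)OC)=CC1(OC)OC | intermediate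
14 | butanedial (succinaldehyde) | O=CCCC=O | starting material
15 | methyl (2R)-2-[(2R)-1,4-dioxobutan-2-yl]-3,3-dimethoxy-4-[(3R)-3-methylhex-5-en-1-yl]-6-oxocyclohex-4-ene-1-carboxylate (Michael adduct, keto/enol at C-1) | C=CC[C@H](C)CCC1=CC(=O)C(C(=O)OC)[C@@H]([C@@H](CC=O)C=O)C1(OC)OC | intermediate
16 | methyl (1R,3R,3aR,7aS)-3-formyl-1-hydroxy-4,4-dimethoxy-5-[(3R)-3-methylhex-5-en-1-yl]-7-oxo-1,2,3,3a,4,7-hexahydro-7aH-indene-7a-carboxylate | C=CC[C@H](C)CCC1=CC(=O)[C@@]2(C(=O)OC)[C@H](O)C[C@@H](C=O)[C@H]2C1(OC)OC | intermediate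
17 | 1-O-TBS ether of 16 (1R,3R,3aR,7aS) | C=CC[C@H](C)CCC1=CC(=O)[C@@]2(C(=O)OC)[C@H](O[Si](C)(C)C(C)(C)C)C[C@@H](C=O)[C@H]2C1(OC)OC | intermediate
18 | 3-[(trimethylsilyl)acetyl] analogue of 17 (1R,3R,3aR,7aS) | C=CC[C@H](C)CCC1=CC(=O)[C@@]2(C(=O)OC)[C@H](O[Si](C)(C)C(C)(C)C)C[C@@H](C(=O)C[Si](C)(C)C)[C@H]2C1(OC)OC | intermediate
19 | 3-acetyl analogue of 17 (1R,3R,3aR,7aS) | C=CC[C@H](C)CCC1=CC(=O)[C@@]2(C(=O)OC)[C@H](O[Si](C)(C)C(C)(C)C)C[C@@H](C(C)=O)[C@H]2C1(OC)OC | intermediate
20 | potassium enolate of 19 (methyl side) | C=CC[C@H](C)CCC1=CC(=O)[C@@]2(C(=O)OC)[C@H](O[Si](C)(C)C(C)(C)C)C[C@@H](C(=C)[O-])[C@H]2C1(OC)OC.[K+] | intermediate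
21 | 3-{1-[(trifluoromethanesulfonyl)oxy]ethenyl} analogue of 17 (1R,3R,3aR,7aS) | C=CC[C@H](C)CCC1=CC(=O)[C@@]2(C(=O)OC)[C@H](O[Si](C)(C)C(C)(C)C)C[C@@H](C(=C)OS(=O)(=O)C(F)(F)F)[C@H]2C1(OC)OC | intermediate
22 | B-alkyl-9-BBN from 21: side chain (3S)-6-(9-borabicyclo[3.3.1]nonan-9-yl)-3-methylhexyl | B1(C2CCCC1CCC2)CCC[C@H](C)CCC3=CC(=O)[C@@]4(C(=O)OC)[C@H](O[Si](C)(C)C(C)(C)C)C[C@@H](C(=C)OS(=O)(=O)C(F)(F)F)[C@H]4C3(OC)OC | intermediate
23 | macrocyclic ketal (6S,13R,14R,16R,17S): 11,11-dimethoxy, 18-oxo, C10=C19, 2-methylidene, 16-OTBS, 17-CO2Me | C=C1CCC[C@H](C)CCC2=CC(=O)[C@@]3(C(=O)OC)[C@H](O[Si](C)(C)C(C)(C)C)C[C@@H]1[C@H]3C2(OC)OC | intermediate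
24 | macrocyclic ene-dione (6S,13R,14R,16R,17S): 11,18-dioxo, C10=C19, 2-methylidene, 16-OTBS, 17-CO2Me | C=C1CCC[C@H](C)CCC2=CC(=O)[C@@]3(C(=O)OC)[C@H](O[Si](C)(C)C(C)(C)C)C[C@@H]1[C@H]3C2=O | intermediate
25 | 11-hydroxy-11-methyl carbinol from 24 (C11 epimers) | C=C1CCC[C@H](C)CCC2=CC(=O)[C@@]3(C(=O)OC)[C@H](O[Si](C)(C)C(C)(C)C)C[C@@H]1[C@H]3C2(C)O | intermediate
26 | β,γ-unsaturated keto ester (6S,13S,14R,16R,17S): C10=C11(CH3), 18-oxo, 16-OTBS, 17-CO2Me | C=C1CCC[C@H](C)CCC2=C(C)[C@@H]3[C@H]1C[C@@H](O[Si](C)(C)C(C)(C)C)[C@]3(C(=O)OC)C(=O)C2 | intermediate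
27 | 16-OTBS 18,20-diol (6S,13S,14R,16R,17R,18S) | C=C1CCC[C@H](C)CCC2=C(C)[C@@H]3[C@H]1C[C@@H](O[Si](C)(C)C(C)(C)C)[C@]3(CO)[C@@H](O)C2 | intermediate
28 | 18,20-O-isopropylidene 16-OTBS (6S,13S,14R,16R,17R,18S) | C=C1CCC[C@H](C)CCC2=C(C)[C@@H]3[C@H]1C[C@@H](O[Si](C)(C)C(C)(C)C)[C@]3(COC(C)(C)O4)[C@@H]4C2 | intermediate
29 | 18,20-O-isopropylidene 16-ol (6S,13S,14R,16R,17S,18S) | C=C1CCC[C@H](C)CCC2=C(C)[C@@H]3[C@H]1C[C@@H](O)[C@]3(COC(C)(C)O4)[C@@H]4C2 | intermediate
30 | 18,20-O-isopropylidene 16-acetate (6S,13S,14R,16R,17R,18S) | C=C1CCC[C@H](C)CCC2=C(C)[C@@H]3[C@H]1C[C@@H](OC(C)=O)[C@]3(COC(C)(C)O4)[C@@H]4C2 | intermediate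
31 | CNP0228496.1 (6S,13S,14R,16R,17R,18S) | C=C1CCC[C@H](C)CCC2=C(C)[C@@H]3[C@H]1C[C@@H](OC(C)=O)[C@]3(CO)[C@@H](O)C2 | target

**Count and risks**
Total steps: 15. Longest linear sequence: 15 (1 → 31; 8 and 14 are bought).

Most likely to fail:

- **Step 7 (the proposed new domino).** Reactivity of the hindered acceptor, syn selectivity at C14, and the C16 aldol configuration are all unproven. The fallback uses known chemistry, sets out from 13 and comes back at 19. A chiral primary‑amine–thiourea‑catalysed enamine Michael addition of commercial 5‑hydroxypentan‑2‑one (a known reaction class for ketones with alkylidene 1,3‑dicarbonyl acceptors) gives the hydroxy ketone Michael adduct F1. Parikh–Doering oxidation gives the keto aldehyde F2, which Et3N closes by intramolecular aldol of the β‑keto ester to the hydroxy methyl ketone F3. TBSOTf/2,6‑lutidine then gives 19, so steps 8 and 9 are not needed.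

- **Step 11 (11‑membered ring by B‑alkyl Suzuki coupling).** The fallback sets out from 17 and comes back at 23. Vinylmagnesium bromide at −78 °C gives the allylic alcohol F4. Ring‑closing metathesis (Grubbs II, 1 mM, CH2Cl2, 40 °C) joins the vinyl CH to C4 with loss of ethene and gives the macrocyclic allylic alcohol F5. Dess–Martin oxidation gives the macrocyclic enone F6, and Stryker's reagent reduces only this unhindered enone to the macrocyclic ketone F7. At F7, C14 can be equilibrated with DBU toward the configuration the ring prefers. Lombardo methylenation gives 23, which is hydrolysed to 24 as in step 11.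

- **Step 12 (C11 methyl and deconjugative deoxygenation).** Site selectivity between C11 and C18, and elimination from a metal alkoxide, are the concerns. The fallback sets out from 24 and comes back at 26. Wittig methylenation at the less hindered C11 carbonyl gives the linear dienone F8. Dissolving‑metal (Li/NH3, t‑BuOH, brief) or SmI2/HMPA 1,6‑reduction with kinetic protonation at C19 then gives 26.

The C18 configuration from step 13 and the double oxidation in step 6 are the next weakest points.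

**Further compounds**
F1 | step 7 | methyl (2R)-2-[(3R)-1-hydroxy-4-oxopentan-3-yl]-3,3-dimethoxy-4-[(3R)-3-methylhex-5-en-1-yl]-6-oxocyclohex-4-ene-1-carboxylate | C=CC[C@H](C)CCC1=CC(=O)C(C(=O)OC)[C@@H]([C@@H](CCO)C(C)=O)C1(OC)OC
F2 | step 7 | methyl (2R)-2-[(3R)-1,4-dioxopentan-3-yl]-3,3-dimethoxy-4-[(3R)-3-methylhex-5-en-1-yl]-6-oxocyclohex-4-ene-1-carboxylate | C=CC[C@H](C)CCC1=CC(=O)C(C(=O)OC)[C@@H]([C@@H](CC=O)C(C)=O)C1(OC)OC
F3 | step 7 | methyl (1R,3R,3aR,7aS)-3-acetyl-1-hydroxy-4,4-dimethoxy-5-[(3R)-3-methylhex-5-en-1-yl]-7-oxo-1,2,3,3a,4,7-hexahydro-7aH-indene-7a-carboxylate | C=CC[C@H](C)CCC1=CC(=O)[C@@]2(C(=O)OC)[C@H](O)C[C@@H](C(C)=O)[C@H]2C1(OC)OC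
F4 | step 11 | 3-(1-hydroxyprop-2-en-1-yl) analogue of 17 (carbinol epimers; ring stereocentres as in 17) | C=CC[C@H](C)CCC1=CC(=O)[C@@]2(C(=O)OC)[C@H](O[Si](C)(C)C(C)(C)C)C[C@@H](C(O)C=C)[C@H]2C1(OC)OC
F5 | step 11 | macrocyclic allylic alcohol: 2-hydroxy, C3=C4 analogue of 23 without the methylidene (ring stereocentres as in 23) | OC1C=CC[C@H](C)CCC2=CC(=O)[C@@]3(C(=O)OC)[C@H](O[Si](C)(C)C(C)(C)C)C[C@@H]1[C@H]3C2(OC)OC
F6 | step 11 | macrocyclic enone: 2-oxo, C3=C4 analogue of 23 (ring stereocentres as in 23) | O=C1C=CC[C@H](C)CCC2=CC(=O)[C@@]3(C(=O)OC)[C@H](O[Si](C)(C)C(C)(C)C)C[C@@H]1[C@H]3C2(OC)OC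
F7 | step 11 | macrocyclic ketone: 2-oxo analogue of 23 (ring stereocentres as in 23) | O=C1CCC[C@H](C)CCC2=CC(=O)[C@@]3(C(=O)OC)[C@H](O[Si](C)(C)C(C)(C)C)C[C@@H]1[C@H]3C2(OC)OC
F8 | step 12 | 11-methylidene dienone: 24 with C11=CH2 in place of C11=O (stereocentres as in 24) | C=C1CCC[C@H](C)CCC2=CC(=O)[C@@]3(C(=O)OC)[C@H](O[Si](C)(C)C(C)(C)C)C[C@@H]1[C@H]3C2=C
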